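**Plan**

- The target is a trans‑dibromocyclobutane whose other two ring carbons (C5 and C6 of the dispiro skeleton) are each the spiro γ‑carbon of a 4‑bromobutenolide. Each spiro carbon bears the lactone oxygen (O1, O7) and is bonded to the brominated vinylic carbon (C4, C10). This is the pattern left when Br+ and a carboxylate add across the ring‑side C=C of a 2,3‑allenoic acid whose allene terminus is a cyclobutane carbon.
- Retrosynthesis: the two acetates go back to silyl ethers. Both spiro C–O bonds and both vinylic C–Br bonds are then cut together to a 1,2‑bis(vinylidene)cyclobutane diacid. Each allene–CO2H bond is cut to a propargylic ester and CO, and the two ring–alkyne bonds are cut to trans‑3,4‑dibromocyclobutane‑1,2‑dione and the silyl ethers of (S)‑ and (R)‑hex‑1‑yn‑3‑ol.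
- Forward: the four‑membered ring is carried from 1,2‑bis(trimethylsilyloxy)cyclobutene (dione, enedione, bromine adduct). The two C6 chains are joined by successive organocerium additions, CO is inserted on both arms, and both butenolide rings close in one operation.
- Stereochemistry: the side‑chain carbinols come from the two enantiomeric alkynols. The absolute configuration of the core is fixed by separating the two diastereomeric mono‑adducts formed from the racemic dibromide.
- Each alkyne is planned to add anti to the neighbouring bromine. Anti SN2′ carbonylation turns each carbinol into an allene axis, and the axis delivers the lactone oxygen to one ring face, trans to the adjacent bromine.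

Key step: step 10

Remark: dibromodione 9 is formed as the racemate and only its (3R,4R) enantiomer (the one drawn) is carried on after step 6; in the SMILES each allene axis is encoded on the central allene carbon, read against the four substituents of the two terminal carbons in the order written.

**Route**

Step 1
Reactants: 1 (S)-hex-1-yn-3-ol
Product: 2 tert-butyl{[(3S)-hex-1-yn-3-yl]oxy}dimethylsilane
Conditions: TBSCl, imidazole, DMF, 0 °C to rt
Reagents that add atoms: tert-butyldimethylsilyl chloride CC(C)(C)[Si](C)(C)Cl
Why: Imidazole-promoted silyl ether formation on a secondary alcohol is routine and does not touch the carbinol stereocentre.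

Step 2
Reactants: 3 (R)-hex-1-yn-3-ol
Product: 4 tert-butyl{[(3R)-hex-1-yn-3-yl]oxy}dimethylsilane
Conditions: TBSCl, imidazole, DMF, 0 °C to rt
Reagents that add atoms: tert-butyldimethylsilyl chloride CC(C)(C)[Si](C)(C)Cl
Why: The same silyl ether formation protects the enantiomeric alkynol with its configuration unchanged.

Step 3
Reactants: 5 1,2-bis(trimethylsilyloxy)cyclobutene
Product: 6 cyclobutane-1,2-dione
Conditions: Br2 (1.0 equiv), pentane, −60 °C to rt, moisture excluded
Reagents that add atoms: none
Why: Bromination of the enediol bis(silyl ether) (oxidative desilylation of an acyloin derivative) expels bromotrimethylsilane twice and should give the dione under anhydrous, base-free conditions that avoid benzilic-type ring contraction.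

Step 4
Reactants: 6 cyclobutane-1,2-dione
Product: 8 cyclobut-3-ene-1,2-dione, via 3-bromocyclobutane-1,2-dione 7 (not isolated)
Conditions: Br2 (1.0 equiv), CH2Cl2, 0 °C; then i-Pr2NEt (2.0 equiv), −40 °C; cold filtration
Reagents that add atoms: none
Why: α-Bromination of the ketone through its enol followed by E1cB dehydrobromination (the C4 proton is α to C1=O and the bromide is β to it) should give the enedione, the hindered amine limiting nucleophilic attack on the strained dione.

Step 5
Reactants: 8 cyclobut-3-ene-1,2-dione
Product: 9 rac-trans-3,4-dibromocyclobutane-1,2-dione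
Conditions: Br2 (1.0 equiv), CH2Cl2, −20 to 0 °C, dark
Reagents that add atoms: bromine BrBr
Why: Electrophilic anti addition of bromine across the strained enedione C=C (bromonium opening) should give the trans-dibromide as the racemate, trans also being the thermodynamic arrangement of the two enolisable α-bromo centres.

Step 6
Reactants: 2 tert-butyl{[(3S)-hex-1-yn-3-yl]oxy}dimethylsilane; 9 rac-trans-3,4-dibromocyclobutane-1,2-dione
Product: 12 (2R,3R,4R)-3,4-dibromo-2-hydroxy-2-[(3S)-3-(tert-butyldimethylsilyloxy)hex-1-yn-1-yl]cyclobutan-1-one, via (S)-lithium acetylide 10 (not isolated), via (S)-alkynylcerium dichloride 11 (not isolated)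
Conditions: 2, n-BuLi, THF, −78 °C; CeCl3 (anhydrous), −78 °C; cannulated into 9 (1.1 equiv), THF, −78 °C; AcOH, −78 °C; chromatographic separation of the two diastereomers
Reagents that add atoms: none
Why: Organocerium 1,2-addition to a ketone: the weakly basic cerium acetylide should add to one carbonyl of the strained dione faster than it removes HBr, entering anti to the bromine on the adjacent α-carbon (polar Felkin–Anh and steric control) so that the new hydroxyl is cis to that bromine, and because 9 is racemic the (S)-side chain turns its two enantiomers into two separable diastereomers, of which the (2R,3R,4R) one fixes the absolute configuration of the core.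

Step 7
Reactants: 12 (2R,3R,4R)-3,4-dibromo-2-hydroxy-2-[(3S)-3-(tert-butyldimethylsilyloxy)hex-1-yn-1-yl]cyclobutan-1-one; 4 tert-butyl{[(3R)-hex-1-yn-3-yl]oxy}dimethylsilane
Product: 15 (1R,2R,3R,4R)-3,4-dibromo-1-[(3S)-3-(tert-butyldimethylsilyloxy)hex-1-yn-1-yl]-2-[(3R)-3-(tert-butyldimethylsilyloxy)hex-1-yn-1-yl]cyclobutane-1,2-diol, via (R)-lithium acetylide 13 (not isolated), via (R)-alkynylcerium dichloride 14 (not isolated)
Conditions: 4 (2.3 equiv), n-BuLi, THF, −78 °C; CeCl3 (anhydrous), −78 °C; then 12, −78 °C; AcOH, −78 °C
Reagents that add atoms: none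
Why: A second organocerium 1,2-addition, after one equivalent of 14 has been spent on the hydroxyl proton, should take place anti to the α-bromine of the remaining ketone and anti to the alkynyl group on the neighbouring carbinol carbon, that is on the face of the cerium alkoxide, which sets the second carbinol and gives the trans-diol with each hydroxyl cis to its adjacent bromine.

Step 8
Reactants: 15 (1R,2R,3R,4R)-3,4-dibromo-1,2-dialkynylcyclobutane-1,2-diol
Product: 16 bis(trifluoroacetate) of diol 15
Conditions: (CF3CO)2O, pyridine, CH2Cl2, −20 to 0 °C; used without chromatography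
Reagents that add atoms: trifluoroacetic anhydride O=C(OC(=O)C(F)(F)F)C(F)(F)F
Why: Acylation of the two tertiary alcohols with the highly reactive anhydride (trifluoroacetylation) should be complete at low temperature without touching the carbinol configuration, ionisation being disfavoured at these electron-poor cyclobutyl carbons.

Step 9
Reactants: 16 bis(trifluoroacetate) of diol 15
Product: 17 (aS,aS)-bis(allenoic acid) on the (3R,4R)-3,4-dibromocyclobutane-1,2-diylidene core
Conditions: Pd(PPh3)4 (10 mol%), CO (1 atm), 2,6-lutidine, THF/H2O (10:1), 0 °C to rt; used at once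
Reagents that add atoms: carbon monoxide [C-]#[O+]; water O
Why: Palladium-catalysed hydroxycarbonylation of propargylic esters: zerovalent palladium displaces each trifluoroacetate in an anti SN2′ sense to an allenylpalladium species, CO inserts with retention and water cleaves the acyl complex, so each carboxyl group should end on the ring face opposite to the departed ester, i.e. anti to the bromine on the neighbouring ring carbon, which sets both allene axes.

Step 10
Reactants: 17 (aS,aS)-bis(allenoic acid)
Product: 19 (5S,6S,11R,12R)-4,10,11,12-tetrabromo-3-[(1S)-1-(tert-butyldimethylsilyloxy)butyl]-9-[(1R)-1-(tert-butyldimethylsilyloxy)butyl]-1,7-dioxadispiro[4.0.4.2]dodeca-3,9-diene-2,8-dione, via mono-butenolide allenoic acid 18 (not isolated)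
Conditions: NBS (2.1 equiv), K2CO3 (0.2 equiv), MeCN, −20 to 0 °C, dark
Reagents that add atoms: N-bromosuccinimide O=C1CCC(=O)N1Br
Why: Proposed new method: NBS transfers Br+ to the central carbon of each allene on the side away from its carboxyl group, and the carboxyl oxygen opens the resulting bromonium ion at the cyclobutane terminus from the opposite side, forming the spiro C–O bond and the vinylic C–Br bond of a 4-bromobutenolide; done twice on a conjugated 1,2-bis(vinylidene)cyclobutane this is without precedent, the closest known reaction being the halolactonisation of single 2,3-allenoic acids to β-halobutenolides. Each five-membered ring closes in a 5-endo mode with respect to the ring-side C=C of its allene (oxygen to C5, then oxygen to C6), the second closure taking place on the now isolated allene of 18. The configuration of each spiro carbon is dictated by its allene axis: the carboxyl group sits on one face of the cyclobutane and can deliver oxygen only to that face, which is anti to the bromine on the neighbouring CHBr carbon, so O1 and O7 end trans to the bromines at C12 and C11. The step needs axis-to-centre transfer without scrambling and attack at the ring-side C=C only; the inductively destabilised cyclobutyl cation should favour a bridged bromonium ion over an open allyl cation, the silyl ethers keep the carbinol oxygens from closing 2,5-dihydrofurans, and the C=C conjugated to CO2H is the less nucleophilic π bond.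

Step 11
Reactants: 19 bis(silyl ether) bis(bromobutenolide)
Product: 20 (5S,6S,11R,12R)-4,10,11,12-tetrabromo-3-[(1S)-1-hydroxybutyl]-9-[(1R)-1-hydroxybutyl]-1,7-dioxadispiro[4.0.4.2]dodeca-3,9-diene-2,8-dione
Conditions: HF·pyridine, THF, 0 °C to rt
Reagents that add atoms: none
Why: Acidic fluoride-mediated desilylation cleaves the two secondary silyl ethers and should leave the lactones, the vinylic bromides and the secondary bromides untouched.

Step 12
Reactants: 20 diol
Product: 21 (5S,6S,11R,12R)-3-[(1S)-1-acetoxybutyl]-9-[(1R)-1-acetoxybutyl]-4,10,11,12-tetrabromo-1,7-dioxadispiro[4.0.4.2]dodeca-3,9-diene-2,8-dione (CNP0266230.1)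
Conditions: Ac2O, Sc(OTf)3 (2 mol%), MeCN, 0 °C
Reagents that add atoms: acetic anhydride CC(=O)OC(C)=O
Why: Lewis-acid-catalysed acetylation with the anhydride esterifies both secondary alcohols with retention and avoids nucleophilic amine catalysts that could displace the β-bromides of the butenolides by addition–elimination.

**Compound list**

1 | (S)-hex-1-yn-3-ol | CCC[C@H](O)C#C | starting material
2 | tert-butyl{[(3S)-hex-1-yn-3-yl]oxy}dimethylsilane | CCC[C@H](O[Si](C)(C)C(C)(C)C)C#C | intermediate
3 | (R)-hex-1-yn-3-ol | CCC[C@@H](O)C#C | starting material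
4 | tert-butyl{[(3R)-hex-1-yn-3-yl]oxy}dimethylsilane | CCC[C@@H](O[Si](C)(C)C(C)(C)C)C#C | intermediate
5 | 1,2-bis(trimethylsilyloxy)cyclobutene | C[Si](C)(C)OC1=C(O[Si](C)(C)C)CC1 | starting material
6 | cyclobutane-1,2-dione | O=C1CCC1=O | intermediate
7 | 3-bromocyclobutane-1,2-dione (racemic, not isolated) | O=C1CC(Br)C1=O | intermediate
8 | cyclobut-3-ene-1,2-dione | O=C1C=CC1=O | intermediate
9 | rac-trans-3,4-dibromocyclobutane-1,2-dione (3R,4R enantiomer drawn) | O=C1[C@@H](Br)[C@H](Br)C1=O | intermediate
10 | lithium (3S)-3-(tert-butyldimethylsilyloxy)hex-1-yn-1-ide (not isolated) | CCC[C@H](O[Si](C)(C)C(C)(C)C)C#C[Li] | intermediate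
11 | [(3S)-3-(tert-butyldimethylsilyloxy)hex-1-yn-1-yl]cerium dichloride (not isolated) | CCC[C@H](O[Si](C)(C)C(C)(C)C)C#C[Ce](Cl)Cl | intermediate
12 | (2R,3R,4R)-3,4-dibromo-2-hydroxy-2-[(3S)-3-(tert-butyldimethylsilyloxy)hex-1-yn-1-yl]cyclobutan-1-one (OH cis to the bromine at C3, bromines trans) | CCC[C@H](O[Si](C)(C)C(C)(C)C)C#C[C@]1(O)[C@@H](Br)[C@H](Br)C1=O | intermediate
13 | lithium (3R)-3-(tert-butyldimethylsilyloxy)hex-1-yn-1-ide (not isolated) | CCC[C@@H](O[Si](C)(C)C(C)(C)C)C#C[Li] | intermediate
14 | [(3R)-3-(tert-butyldimethylsilyloxy)hex-1-yn-1-yl]cerium dichloride (not isolated) | CCC[C@@H](O[Si](C)(C)C(C)(C)C)C#C[Ce](Cl)Cl | intermediate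
15 | (1R,2R,3R,4R)-3,4-dibromo-1-[(3S)-3-(tert-butyldimethylsilyloxy)hex-1-yn-1-yl]-2-[(3R)-3-(tert-butyldimethylsilyloxy)hex-1-yn-1-yl]cyclobutane-1,2-diol (trans-diol, each OH cis to the adjacent bromine) | CCC[C@H](O[Si](C)(C)C(C)(C)C)C#C[C@]1(O)[C@@H](Br)[C@H](Br)[C@@]1(O)C#C[C@@H](CCC)O[Si](C)(C)C(C)(C)C | intermediate
16 | bis(trifluoroacetate) of diol 15 | CCC[C@H](O[Si](C)(C)C(C)(C)C)C#C[C@]1(OC(=O)C(F)(F)F)[C@@H](Br)[C@H](Br)[C@@]1(OC(=O)C(F)(F)F)C#C[C@@H](CCC)O[Si](C)(C)C(C)(C)C | intermediate
17 | (aS,aS)-bis(allenoic acid): (3R,4R)-3,4-dibromocyclobutane-1,2-diylidene core, ring C1 and C2 each the terminus of an allene =C=C(CO2H)–CH(OTBS)Pr, (S)-carbinol on the C1 arm and (R)-carbinol on the C2 arm, each CO2H on the ring face anti to the bromine of the adjacent CHBr | CCC[C@H](O[Si](C)(C)C(C)(C)C)C(C(=O)O)=[C@]=C1[C@@H](Br)[C@H](Br)C1=[C@]=C(C(=O)O)[C@@H](CCC)O[Si](C)(C)C(C)(C)C | intermediate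
18 | mono-butenolide allenoic acid: spiro 4-bromobutenolide closed on the (S)-arm, (R)-arm still the aS allenoic acid (not isolated) | CCC[C@H](O[Si](C)(C)C(C)(C)C)C1=C(Br)[C@@]2(OC1=O)[C@@H](Br)[C@H](Br)C2=[C@]=C(C(=O)O)[C@@H](CCC)O[Si](C)(C)C(C)(C)C | intermediate
19 | (5S,6S,11R,12R)-4,10,11,12-tetrabromo-3-[(1S)-1-(tert-butyldimethylsilyloxy)butyl]-9-[(1R)-1-(tert-butyldimethylsilyloxy)butyl]-1,7-dioxadispiro[4.0.4.2]dodeca-3,9-diene-2,8-dione | CCC[C@H](O[Si](C)(C)C(C)(C)C)C1=C(Br)[C@@]2(OC1=O)[C@@H](Br)[C@H](Br)[C@@]21OC(=O)C([C@@H](CCC)O[Si](C)(C)C(C)(C)C)=C1Br | intermediate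
20 | (5S,6S,11R,12R)-4,10,11,12-tetrabromo-3-[(1S)-1-hydroxybutyl]-9-[(1R)-1-hydroxybutyl]-1,7-dioxadispiro[4.0.4.2]dodeca-3,9-diene-2,8-dione | CCC[C@H](O)C1=C(Br)[C@@]2(OC1=O)[C@@H](Br)[C@H](Br)[C@@]21OC(=O)C([C@@H](CCC)O)=C1Br | intermediate
21 | (5S,6S,11R,12R)-3-[(1S)-1-acetoxybutyl]-9-[(1R)-1-acetoxybutyl]-4,10,11,12-tetrabromo-1,7-dioxadispiro[4.0.4.2]dodeca-3,9-diene-2,8-dione | CCC[C@H](OC(C)=O)C1=C(Br)[C@@]2(OC1=O)[C@@H](Br)[C@H](Br)[C@@]21OC(=O)C([C@@H](CCC)OC(C)=O)=C1Br | target

**Step count and risks**

Total: 12 steps. Longest linear sequence: 10 steps (5 to 21, steps 3 to 12).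

Steps most likely to fail:

1. Step 10 (Proposed new method). The conjugated bis-allene may be attacked by Br+ in a 1,4-sense or oligomerise before either carboxyl group closes, and an open allyl cation would erase the axis-to-centre transfer. The fallback uses known chemistry and closes one arm at a time, so that no conjugated bis-allene is ever formed. Setting out from hydroxy ketone 12, trifluoroacetic anhydride without amine base would give keto trifluoroacetate F1. Palladium-catalysed hydroxycarbonylation as in step 9 would give keto mono(allenoic acid) F2, an isolated allene. NBS bromolactonisation of this single allenoic acid, a known transformation, would give spiro bromobutenolide ketone F3. Cerium reagent 14 would add to the remaining cyclobutanone anti to its α-bromine to give propargylic carbinol F4, whose trifluoroacetate F5 would be carbonylated to the half-closed acid 18. The route is rejoined at 18, which NBS closes to 19 as a single, precedented bromolactonisation.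

2. Step 9. The tertiary trifluoroacetates may solvolyse in the aqueous medium, the allenylpalladium intermediate may expel the neighbouring bromide or ester (1,4-elimination to an enyne) faster than it inserts CO, and palladium may insert into the allylic C–Br bonds of the product. The fallback moves to anhydrous ester formation and unmasks the acids separately. Setting out from diol 15, methyl chloroformate with pyridine and DMAP would give bis(methyl carbonate) F6. Decarboxylative methoxycarbonylation (Pd2(dba)3, PPh3, CO under pressure, MeOH) would give bis(methyl allenoate) F7 in the same anti SN2′ sense. Me3SnOH in 1,2-dichloroethane would then cleave both methyl esters under near-neutral conditions and return to the route at diacid 17.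

3. Step 6. The bromohydrin alkoxide may contract the ring (semibenzilic pathway) or 9 may lose HBr before addition; facial control by the α-bromine may be weak; and the two diastereomers, whose stereocentres are separated by the alkyne, may resist separation. The fallback alkynylates before brominating. Setting out from enedione 8, cerium reagent 11 would add 1,2 to one carbonyl, which has neither an α-hydrogen nor an α-halogen, to give (4R)-4-hydroxycyclobutenone F8 and its (4S)-epimer F9. These are separated at this stage, which again selects the absolute configuration. Excess 14 would add to the ketone of F8 on the face of the alkoxide to give trans-cyclobutenediol F10. Anti addition of bromine across the cyclobutene, each bromide expected to enter beside and on the side of a hydroxyl group, would return to the route at diol 15; this diastereoselectivity would have to be checked.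

**Further compounds**

F1 | step 10 | keto trifluoroacetate (trifluoroacetate of 12) | CCC[C@H](O[Si](C)(C)C(C)(C)C)C#C[C@]1(OC(=O)C(F)(F)F)[C@@H](Br)[C@H](Br)C1=O
F2 | step 10 | keto mono(allenoic acid), CO2H anti to the adjacent ring bromine | CCC[C@H](O[Si](C)(C)C(C)(C)C)C(C(=O)O)=[C@]=C1[C@@H](Br)[C@H](Br)C1=O
F3 | step 10 | spiro bromobutenolide ketone | CCC[C@H](O[Si](C)(C)C(C)(C)C)C1=C(Br)[C@@]2(OC1=O)[C@@H](Br)[C@H](Br)C2=O
F4 | step 10 | propargylic carbinol from addition of 14 to F3 | CCC[C@H](O[Si](C)(C)C(C)(C)C)C1=C(Br)[C@@]2(OC1=O)[C@@H](Br)[C@H](Br)[C@@]2(O)C#C[C@@H](CCC)O[Si](C)(C)C(C)(C)C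
F5 | step 10 | trifluoroacetate of F4 | CCC[C@H](O[Si](C)(C)C(C)(C)C)C1=C(Br)[C@@]2(OC1=O)[C@@H](Br)[C@H](Br)[C@@]2(OC(=O)C(F)(F)F)C#C[C@@H](CCC)O[Si](C)(C)C(C)(C)C
F6 | step 9 | bis(methyl carbonate) of diol 15 | CCC[C@H](O[Si](C)(C)C(C)(C)C)C#C[C@]1(OC(=O)OC)[C@@H](Br)[C@H](Br)[C@@]1(OC(=O)OC)C#C[C@@H](CCC)O[Si](C)(C)C(C)(C)C
F7 | step 9 | bis(methyl allenoate), dimethyl ester of 17 | CCC[C@H](O[Si](C)(C)C(C)(C)C)C(C(=O)OC)=[C@]=C1[C@@H](Br)[C@H](Br)C1=[C@]=C(C(=O)OC)[C@@H](CCC)O[Si](C)(C)C(C)(C)C
F8 | step 6 | (4R)-4-hydroxy-4-[(3S)-3-(tert-butyldimethylsilyloxy)hex-1-yn-1-yl]cyclobut-2-en-1-one | CCC[C@H](O[Si](C)(C)C(C)(C)C)C#C[C@]1(O)C=CC1=O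
F9 | step 6 | (4S)-epimer of F8 | CCC[C@H](O[Si](C)(C)C(C)(C)C)C#C[C@@]1(O)C=CC1=O
F10 | step 6 | (1R,2R)-1-[(3S)-3-(tert-butyldimethylsilyloxy)hex-1-yn-1-yl]-2-[(3R)-3-(tert-butyldimethylsilyloxy)hex-1-yn-1-yl]cyclobut-3-ene-1,2-diol (trans-diol) | CCC[C@H](O[Si](C)(C)C(C)(C)C)C#C[C@]1(O)C=C[C@@]1(O)C#C[C@@H](CCC)O[Si](C)(C)C(C)(C)C
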